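## Retrosynthetic overview

1. Leoligin 13 is disconnected to angelic acid and primary alcohol 11; the ester is made last by Mitsunobu coupling so the Z-alkene is never exposed to acyl activation.
2. The tetrahydrofuran of 11 comes from triol 10 by benzylic SN1 cycloetherification; 10 comes from γ-lactone 6 by aldol with 3,4-dimethoxybenzaldehyde and hydride reduction, so the lactone O–CH2–CH–CH unit is carried into the tetrahydrofuran.
3. Lactone 6 comes from bicyclic lactone 5 by hydrogenolysis of its donor–acceptor cyclopropane bond; the cyclopropane is a latent benzyl group.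
4. Bicycle 5 comes from allylic diazoacetate 4 by an enantioselective intramolecular cyclopropanation that closes the cyclopropane and the γ-lactone together and fixes C5 of 5, which becomes C4 of leoligin.
5. Ring order: cyclopropane and lactone together (step 2), cyclopropane opened (step 3), lactone opened (step 5), tetrahydrofuran closed (step 6).

Assumption: Rh2(4R-MPPIM)4 is taken to give the (1S,5R) lactone series, by analogy with S-ligand carboxamidates giving (1R,5S) from allyl diazoacetate; if the sense is opposite, the S-ligand catalyst is used.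

## Route

Step 1
Reactants: 1 (E)-3-(3,4-dimethoxyphenyl)prop-2-en-1-ol; 2 glyoxylic acid chloride p-toluenesulfonylhydrazone
Product: 4 (E)-3-(3,4-dimethoxyphenyl)allyl diazoacetate, via tosylhydrazone ester 3 (not isolated)
Conditions: 2 (1.8 equiv), PhNMe2 (1.8 equiv), CH2Cl2, 0 °C; then Et3N (5 equiv), 0 °C → rt
Reagents that add atoms: none
Why: Corey–Myers diazoacetate synthesis: O-acylation by the acid chloride, then triethylamine-induced loss of p-toluenesulfinate from the tosylhydrazone gives the diazo ester; no stereocentre is formed.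

Step 2
Reactants: 4 (E)-3-(3,4-dimethoxyphenyl)allyl diazoacetate
Product: 5 (1S,5R,6R)-6-(3,4-dimethoxyphenyl)-3-oxabicyclo[3.1.0]hexan-2-one (aryl exo)
Conditions: Rh2(4R-MPPIM)4 (1 mol %), CH2Cl2, reflux, syringe-pump addition of 4 over 10 h
Reagents that add atoms: none
Why: Doyle-type enantioselective intramolecular cyclopropanation: the chiral dirhodium carboxamidate carbene adds to the electron-rich E-styrenyl alkene, closing the γ-lactone and the cyclopropane in one operation; the E geometry puts the aryl group exo and the catalyst's face selection sets C1, C5 and C6.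

Step 3
Reactants: 5 (1S,5R,6R)-6-(3,4-dimethoxyphenyl)-3-oxabicyclo[3.1.0]hexan-2-one
Product: 6 (R)-4-(3,4-dimethoxybenzyl)dihydrofuran-2(3H)-one
Conditions: H2 (3 atm), 10% Pd/C, EtOAc, rt
Reagents that add atoms: none
Why: Catalytic hydrogenolysis of a donor–acceptor cyclopropane: the C1–C6 bond, benzylic and α to the carbonyl, is the weakest and is cleaved, while C5 is untouched and keeps its R configuration.

Step 4
Reactants: 6 (R)-4-(3,4-dimethoxybenzyl)dihydrofuran-2(3H)-one; 7 3,4-dimethoxybenzaldehyde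
Product: 9 (3S,4R)-4-(3,4-dimethoxybenzyl)-3-[(3,4-dimethoxyphenyl)(hydroxy)methyl]dihydrofuran-2(3H)-one (both carbinol epimers), via lithium enolate 8 (not isolated)
Conditions: LiN(SiMe3)2 (1.1 equiv), THF, −78 °C; then 7, −78 °C; aq NH4Cl at −78 °C
Reagents that add atoms: none
Why: Lithium enolate aldol addition: the aldehyde approaches anti to the β-benzyl group, setting C3 trans to C4 (3S); the carbinol centre forms as a mixture, which does not matter because it is ionised in step 6.

Step 5
Reactants: 9 (3S,4R)-4-(3,4-dimethoxybenzyl)-3-[(3,4-dimethoxyphenyl)(hydroxy)methyl]dihydrofuran-2(3H)-one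
Product: 10 (2R,3R)-3-(3,4-dimethoxybenzyl)-2-[(3,4-dimethoxyphenyl)(hydroxy)methyl]butane-1,4-diol (both carbinol epimers)
Conditions: LiAlH4 (2.5 equiv), THF, 0 °C → rt; H2O, 15% aq NaOH work-up
Reagents that add atoms: none
Why: Hydride reduction of the lactone to the 1,4-diol; no stereocentre is touched.

Step 6
Reactants: 10 (2R,3R)-3-(3,4-dimethoxybenzyl)-2-[(3,4-dimethoxyphenyl)(hydroxy)methyl]butane-1,4-diol
Product: 11 [(2S,3R,4R)-4-(3,4-dimethoxybenzyl)-2-(3,4-dimethoxyphenyl)tetrahydrofuran-3-yl]methanol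
Conditions: camphorsulfonic acid (10 mol %), CH2Cl2, 0 °C → rt; quench with Et3N
Reagents that add atoms: none
Why: Acid-catalysed SN1 cycloetherification: the 3,4-dimethoxybenzylic cation is trapped 5-exo by the hydroxymethyl on the benzyl-bearing carbon (the other primary hydroxyl could only give an oxetane), and the aryl group settles trans to the C3 substituent (2S), so both carbinol epimers converge.

Step 7
Reactants: 11 [(2S,3R,4R)-4-(3,4-dimethoxybenzyl)-2-(3,4-dimethoxyphenyl)tetrahydrofuran-3-yl]methanol; 12 angelic acid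
Product: 13 leoligin
Conditions: PPh3 (1.5 equiv), DIAD (1.5 equiv), 12 (1.5 equiv), THF, 0 °C → rt
Reagents that add atoms: none
Why: Mitsunobu esterification: the primary alcohol is activated as its alkoxyphosphonium ion and displaced by angelate, so the acid is never an acyl electrophile and the Z-alkene does not isomerise to the tiglate; no stereocentre is involved.

## Compound list

1 | (E)-3-(3,4-dimethoxyphenyl)prop-2-en-1-ol (3,4-dimethoxycinnamyl alcohol) | COc1ccc(/C=C/CO)cc1OC | starting material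
2 | glyoxylic acid chloride p-toluenesulfonylhydrazone, (E)-2-(2-tosylhydrazinylidene)acetyl chloride | Cc1ccc(cc1)S(=O)(=O)N/N=C/C(=O)Cl | starting material
3 | (E)-3-(3,4-dimethoxyphenyl)allyl (E)-2-(2-tosylhydrazinylidene)acetate | COc1ccc(/C=C/COC(=O)/C=N/NS(=O)(=O)c2ccc(C)cc2)cc1OC | intermediate
4 | (E)-3-(3,4-dimethoxyphenyl)allyl diazoacetate | COc1ccc(/C=C/COC(=O)C=[N+]=[N-])cc1OC | intermediate
5 | (1S,5R,6R)-6-(3,4-dimethoxyphenyl)-3-oxabicyclo[3.1.0]hexan-2-one, aryl exo | O=C1OC[C@@H]2[C@@H](c3ccc(OC)c(OC)c3)[C@H]12 | intermediate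
6 | (R)-4-(3,4-dimethoxybenzyl)dihydrofuran-2(3H)-one | O=C1C[C@@H](Cc2ccc(OC)c(OC)c2)CO1 | intermediate
7 | 3,4-dimethoxybenzaldehyde | COc1ccc(C=O)cc1OC | starting material
8 | lithium enolate of 6, lithium (R)-4-(3,4-dimethoxybenzyl)-4,5-dihydrofuran-2-olate | [Li+].[O-]C1=C[C@@H](Cc2ccc(OC)c(OC)c2)CO1 | intermediate
9 | (3S,4R)-4-(3,4-dimethoxybenzyl)-3-[(3,4-dimethoxyphenyl)(hydroxy)methyl]dihydrofuran-2(3H)-one, 3,4-trans, both carbinol epimers | O=C1OC[C@H](Cc2ccc(OC)c(OC)c2)[C@H]1C(O)c1ccc(OC)c(OC)c1 | intermediate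
10 | (2R,3R)-3-(3,4-dimethoxybenzyl)-2-[(3,4-dimethoxyphenyl)(hydroxy)methyl]butane-1,4-diol, both carbinol epimers | OC[C@H](Cc1ccc(OC)c(OC)c1)[C@H](CO)C(O)c1ccc(OC)c(OC)c1 | intermediate
11 | [(2S,3R,4R)-4-(3,4-dimethoxybenzyl)-2-(3,4-dimethoxyphenyl)tetrahydrofuran-3-yl]methanol, 2,3-trans, 3,4-cis | OC[C@H]1[C@@H](Cc2ccc(OC)c(OC)c2)CO[C@@H]1c1ccc(OC)c(OC)c1 | intermediate
12 | angelic acid, (Z)-2-methylbut-2-enoic acid | C/C=C(/C)C(=O)O | starting material
13 | leoligin, [(2S,3R,4R)-4-(3,4-dimethoxybenzyl)-2-(3,4-dimethoxyphenyl)tetrahydrofuran-3-yl]methyl (Z)-2-methylbut-2-enoate | C/C=C(/C)C(=O)OC[C@H]1[C@@H](Cc2ccc(OC)c(OC)c2)CO[C@@H]1c1ccc(OC)c(OC)c1 | target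

## Step count and risks

Total steps: 7. Longest linear sequence: 7 steps (1 → 13).

**Step 2** is the most exposed. The carboxamidate catalyst may give low conversion or eroded enantioselectivity with this very electron-rich cinnamyl ester, and the whole absolute configuration rests on it. The fallback sets out from 1 and returns at 10. Alcohol 1 is transesterified with ethyl 3-(3,4-dimethoxyphenyl)-3-oxopropanoate (cat. DMAP, toluene, reflux) to (E)-3-(3,4-dimethoxyphenyl)allyl 3-(3,4-dimethoxyphenyl)-3-oxopropanoate F1. Diazo transfer with 4-acetamidobenzenesulfonyl azide and Et3N in MeCN gives (E)-3-(3,4-dimethoxyphenyl)allyl 2-diazo-3-(3,4-dimethoxyphenyl)-3-oxopropanoate F2. This acceptor/acceptor diazo ester is cyclised by metalloradical catalysis with the chiral amidoporphyrin complex of divalent cobalt [Co(3,5-DitBu-ChenPhyrin)], using the catalyst enantiomer that gives the 5R series. The product, again with cyclopropane and lactone closed together, is (1S,5R,6S)-1-(3,4-dimethoxybenzoyl)-6-(3,4-dimethoxyphenyl)-3-oxabicyclo[3.1.0]hexan-2-one F3. Hydrogenolysis (H2, Pd/C, EtOAc) of its doubly activated C1–C6 bond gives (3S,4R)-3-(3,4-dimethoxybenzoyl)-4-(3,4-dimethoxybenzyl)dihydrofuran-2(3H)-one F4, and LiBH4 in THF reduces ketone and lactone to triol 10.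

**Step 3** may be sluggish or may cleave some of the C5–C6 bond, giving the α-benzyl lactone. The fallback sets out from 5 and returns at 6. Thiophenol with catalytic Sc(OTf)3 in CH2Cl2 opens the donor–acceptor cyclopropane at the benzylic carbon by a nucleophilic homo-conjugate addition, giving (4R)-4-[(3,4-dimethoxyphenyl)(phenylsulfanyl)methyl]dihydrofuran-2(3H)-one F5. Desulfurisation with Raney Ni in EtOH then gives 6.

**Step 6** may suffer Friedel–Crafts capture of the benzylic cation by the second dimethoxyphenyl ring (aryltetralin), or give a 2,3-cis/trans mixture under acid. The fallback sets out from 6 and returns at 11, and forms the ring C–O bond by oxidation instead of dehydration. Enolate 8 is alkylated with 3,4-dimethoxybenzyl bromide (LiN(SiMe3)2, THF, −78 °C) anti to the existing benzyl group to give (3R,4R)-3,4-bis(3,4-dimethoxybenzyl)dihydrofuran-2(3H)-one F6. LiAlH4 gives the C2-symmetric (2R,3R)-2,3-bis(3,4-dimethoxybenzyl)butane-1,4-diol F7. One equivalent of DDQ in CH2Cl2 over NaHCO3 oxidises one benzylic C–H to the cation, which is trapped by the 4-hydroxyl to give 11. Both benzylic positions are equivalent, so mono-oxidation gives a single constitution, and the neutral medium keeps the product from re-ionising.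

Further compounds
F1 | step 2 | (E)-3-(3,4-dimethoxyphenyl)allyl 3-(3,4-dimethoxyphenyl)-3-oxopropanoate | COc1ccc(/C=C/COC(=O)CC(=O)c2ccc(OC)c(OC)c2)cc1OC
F2 | step 2 | (E)-3-(3,4-dimethoxyphenyl)allyl 2-diazo-3-(3,4-dimethoxyphenyl)-3-oxopropanoate | COc1ccc(/C=C/COC(=O)C(=[N+]=[N-])C(=O)c2ccc(OC)c(OC)c2)cc1OC
F3 | step 2 | (1S,5R,6S)-1-(3,4-dimethoxybenzoyl)-6-(3,4-dimethoxyphenyl)-3-oxabicyclo[3.1.0]hexan-2-one | O=C1OC[C@@H]2[C@@H](c3ccc(OC)c(OC)c3)[C@]12C(=O)c1ccc(OC)c(OC)c1
F4 | step 2 | (3S,4R)-3-(3,4-dimethoxybenzoyl)-4-(3,4-dimethoxybenzyl)dihydrofuran-2(3H)-one | O=C1OC[C@H](Cc2ccc(OC)c(OC)c2)[C@H]1C(=O)c1ccc(OC)c(OC)c1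
F5 | step 3 | (4R)-4-[(3,4-dimethoxyphenyl)(phenylsulfanyl)methyl]dihydrofuran-2(3H)-one, both epimers at the sulfide carbon | O=C1C[C@@H](C(Sc2ccccc2)c2ccc(OC)c(OC)c2)CO1
F6 | step 6 | (3R,4R)-3,4-bis(3,4-dimethoxybenzyl)dihydrofuran-2(3H)-one | O=C1OC[C@H](Cc2ccc(OC)c(OC)c2)[C@H]1Cc1ccc(OC)c(OC)c1
F7 | step 6 | (2R,3R)-2,3-bis(3,4-dimethoxybenzyl)butane-1,4-diol | OC[C@H](Cc1ccc(OC)c(OC)c1)[C@H](CO)Cc1ccc(OC)c(OC)c1
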